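## Retrosynthetic overview

1. The last ring is the 1,2-dioxane (C8, C9, C10, C11, O, O). Its C11–O bond is made last by capture of the C11–C12–C13 allyl cation by the C8 hydroperoxide. This is possible because C11 is allylic to the Z-C12=C13 alkene and sits 1,4 to the tertiary peroxy carbon C8; both C11 carbinol epimers converge.
2. The C8–OOH/C7–O pair is anti, the signature of an E-derived (7S,8S)-epoxide opened at C8 by H2O2 with inversion. The C7 oxygen is acetylated before ring closure.
3. The 14-membered carbocycle comes from a Nozaki–Hiyama–Kishi closure of the C11–C12 bond (Z-vinyl iodide plus aldehyde); the C11 configuration is deliberately left open.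
4. The cis α-methylene-γ-lactone (C1, C2) comes from asymmetric allylboration/lactonisation of a farnesol-derived enal with a Baylis–Hillman-derived 2-(methoxycarbonyl)allylboronate; the epoxide comes from a Shi epoxidation.
5. Ring order: γ-lactone → oxirane (temporary, steps 9–17) → 14-membered carbocycle → 1,2-dioxane.

Key step: step 20

Remark: cembrane numbering is used for the macrocycles (C1 = ring CH bearing C15, C2 = lactone O–CH, C16 = lactone C=O, C17 = exocyclic CH2, methyls on C4, C8, C12), and 3-[(4-methoxybenzyl)oxy]propanal and the L-fructose-derived (ent-)Shi ketone are taken as catalogue items.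

## Route

Step 1
Reactants: 1 (2E,6E)-farnesol
Product: 3 (2E,6E)-10,11-epoxy-10,11-dihydrofarnesol (racemic at the oxirane), via bromohydrin 2 (not isolated)
Conditions: NBS, THF–H2O, 0 °C; then K2CO3, MeOH, rt
Reagents that add atoms: water, O; N-bromosuccinimide, O=C1CCC(=O)N1Br (its bromine is carried only by 2)
Why: Bromohydrin formation followed by base-induced epoxide closure; NBS in aqueous THF is known to select the terminal 10,11-alkene of farnesyl chains (the 2,3-alkene is deactivated by the allylic oxygen), and the new stereocentre is excised in step 2.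

Step 2
Reactants: 3 (2E,6E)-10,11-epoxy-10,11-dihydrofarnesol
Product: 5 (2E,6E)-3,7-dimethyldeca-2,6-diene-1,10-diol, via hydroxy aldehyde 4 (not isolated)
Conditions: HIO4·2H2O, THF–Et2O, 0 °C; then NaBH4, MeOH, 0 °C
Reagents that add atoms: none
Why: Periodic acid hydrolyses the epoxide and cleaves the glycol (Malaprade-type cleavage) to the trisnor aldehyde and acetone, and borohydride reduction of the crude aldehyde avoids isolating the hydroxy aldehyde.

Step 3
Reactants: 5 (2E,6E)-3,7-dimethyldeca-2,6-diene-1,10-diol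
Product: 6 (2E,6E)-10-hydroxy-3,7-dimethyldeca-2,6-dienal
Conditions: MnO2, CH2Cl2, rt
Reagents that add atoms: none
Why: Chemoselective allylic oxidation on MnO2 converts only the allylic alcohol and leaves the saturated primary alcohol and the E-geometry untouched.

Step 4
Reactants: 6 (2E,6E)-10-hydroxy-3,7-dimethyldeca-2,6-dienal
Product: 7 (2E,6E)-10-{[tert-butyl(dimethyl)silyl]oxy}-3,7-dimethyldeca-2,6-dienal
Conditions: TBSCl, imidazole, CH2Cl2, 0 °C → rt
Reagents that add atoms: tert-butyldimethylsilyl chloride, CC(C)(C)[Si](C)(C)Cl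
Why: Silyl ether formation masks the later C11 aldehyde as a group that should survive acid catalysis, Shi epoxidation and DDQ and is removed by buffered fluoride.

Step 5
Reactants: 8 3-[(4-methoxybenzyl)oxy]propanal; 9 methyl acrylate
Product: 10 methyl 3-hydroxy-5-[(4-methoxybenzyl)oxy]-2-methylidenepentanoate (racemic)
Conditions: DABCO (1 equiv), MeOH (cat.), neat, rt, several days
Reagents that add atoms: none
Why: Morita–Baylis–Hillman reaction (amine adds to the acrylate, the ammonium enolate adds to the aldehyde, elimination returns the amine); the racemic carbinol centre is erased in step 7.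

Step 6
Reactants: 10 methyl 3-hydroxy-5-[(4-methoxybenzyl)oxy]-2-methylidenepentanoate
Product: 11 methyl 3-acetoxy-5-[(4-methoxybenzyl)oxy]-2-methylidenepentanoate (racemic)
Conditions: Ac2O, pyridine, DMAP (cat.), CH2Cl2, 0 °C
Reagents that add atoms: acetic anhydride, CC(=O)OC(C)=O
Why: DMAP-catalysed acylation turns the hydroxyl into the leaving group needed for the SN2′ borylation.

Step 7
Reactants: 11 methyl 3-acetoxy-5-[(4-methoxybenzyl)oxy]-2-methylidenepentanoate
Product: 12 methyl (2E)-5-[(4-methoxybenzyl)oxy]-2-[(4,4,5,5-tetramethyl-1,3,2-dioxaborolan-2-yl)methyl]pent-2-enoate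
Conditions: B2pin2, CuCl (10 mol %), KOAc (10 mol %), DMF, rt
Reagents that add atoms: bis(pinacolato)diboron, CC1(C)OB(OC1(C)C)B1OC(C)(C)C(C)(C)O1
Why: Copper-catalysed SN2′ borylation of a Baylis–Hillman acetate (Cu–Bpin adds to the acrylate terminus, β-acetoxy elimination) should give the trisubstituted enoate with the alkyl chain trans to the ester (2E), i.e. cis to CH2B, the geometry step 8 needs.

Step 8
Reactants: 7 (2E,6E)-10-{[tert-butyl(dimethyl)silyl]oxy}-3,7-dimethyldeca-2,6-dienal; 12 methyl (2E)-5-[(4-methoxybenzyl)oxy]-2-[(pinacolboryl)methyl]pent-2-enoate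
Product: 14 (4S,5S)-5-[(1E,5E)-9-{[tert-butyl(dimethyl)silyl]oxy}-2,6-dimethylnona-1,5-dien-1-yl]-4-{2-[(4-methoxybenzyl)oxy]ethyl}-3-methylideneoxolan-2-one, via O-boryl hydroxy ester 13 (not isolated)
Conditions: (R)-TRIP (10 mol %), 4 Å MS, toluene, 0 °C → rt; then PPTS (cat.), 40 °C
Reagents that add atoms: none
Why: Chiral-phosphoric-acid-catalysed allylboration through a closed chair transition state followed by lactonisation: the chain cis to CH2B sits axial and gives the syn adduct (the cis-4,5-disubstituted lactone), while the catalyst (Re-face attack on the enal in the accepted model for (R)-TRIP; its antipode is used if the opposite sense is found) sets C5 and with it C4.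

Step 9
Reactants: 14 cis-lactone from step 8
Product: 15 (4S,5S)-5-[(1E)-4-[(2S,3S)-3-(3-{[tert-butyl(dimethyl)silyl]oxy}propyl)-3-methyloxiran-2-yl]-2-methylbut-1-en-1-yl]-4-{2-[(4-methoxybenzyl)oxy]ethyl}-3-methylideneoxolan-2-one
Conditions: ent-Shi ketone (30 mol %), Oxone, K2CO3, Bu4NHSO4, MeCN–DMM–aq. borate buffer (pH 10.5), 0 °C
Reagents that add atoms: Oxone (potassium peroxymonosulfate), [K+].[O-]S(=O)(=O)OO
Why: Shi asymmetric epoxidation (chiral dioxirane, spiro transition state): the L-fructose-derived ketone should give the (S,S)-epoxide of the E-trisubstituted alkene (the D-fructose ketone gives the R,R series), and only this alkene should react because the other trisubstituted alkene is deactivated by the allylic lactone oxygen and the methylene lactone is electron-poor.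

Step 10
Reactants: 15 epoxy lactone from step 9
Product: 16 (4S,5S)-5-[(1E)-4-[(2S,3S)-3-(3-{[tert-butyl(dimethyl)silyl]oxy}propyl)-3-methyloxiran-2-yl]-2-methylbut-1-en-1-yl]-4-(2-hydroxyethyl)-3-methylideneoxolan-2-one
Conditions: DDQ, CH2Cl2–pH 7 buffer (10:1), 0 °C
Reagents that add atoms: none
Why: Oxidative PMB ether cleavage with DDQ is neutral in buffer, so epoxide, silyl ether and methylene lactone should survive and no alkoxide is formed next to the Michael acceptor.

Step 11
Reactants: 16 primary alcohol from step 10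
Product: 17 (4S,5S)-5-[(1E)-4-[(2S,3S)-3-(3-{[tert-butyl(dimethyl)silyl]oxy}propyl)-3-methyloxiran-2-yl]-2-methylbut-1-en-1-yl]-3-methylidene-4-(2-oxoethyl)oxolan-2-one
Conditions: Dess–Martin periodinane, NaHCO3, CH2Cl2, 0 °C → rt
Reagents that add atoms: none
Why: Dess–Martin oxidation under bicarbonate buffer gives the aldehyde without acid that could open the epoxide or base that could isomerise the methylene lactone.

Step 12
Reactants: 17 aldehyde from step 11
Product: 18 (4S,5S)-5-[(1E)-4-[(2S,3S)-3-(3-{[tert-butyl(dimethyl)silyl]oxy}propyl)-3-methyloxiran-2-yl]-2-methylbut-1-en-1-yl]-4-[(2Z)-3-iodobut-2-en-1-yl]-3-methylideneoxolan-2-one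
Conditions: Ph3P+CH(CH3)I I−, NaHMDS, THF, −78 °C; then 17, HMPA, −78 → −20 °C
Reagents that add atoms: (1-iodoethyl)triphenylphosphonium iodide, CC(I)[P+](c1ccccc1)(c1ccccc1)c1ccccc1.[I-]
Why: Stork–Zhao-type Wittig olefination with the α-iodo ylide gives 2-iodo-2-alkenes with iodine cis to the chain (Z) under low-temperature kinetic control, and the preformed ylide should react with the aldehyde faster than with the lactone.

Step 13
Reactants: 18 Z-vinyl iodide from step 12
Product: 19 (4S,5S)-5-[(1E)-4-[(2S,3S)-3-(3-hydroxypropyl)-3-methyloxiran-2-yl]-2-methylbut-1-en-1-yl]-4-[(2Z)-3-iodobut-2-en-1-yl]-3-methylideneoxolan-2-one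
Conditions: TBAF, AcOH (1:1), THF, 0 °C → rt
Reagents that add atoms: none
Why: Fluoride desilylation buffered with acetic acid frees the primary alcohol without a basic alkoxide that could attack the epoxide or the methylene lactone.

Step 14
Reactants: 19 primary alcohol from step 13
Product: 20 (4S,5S)-4-[(2Z)-3-iodobut-2-en-1-yl]-5-[(1E)-2-methyl-4-[(2S,3S)-3-methyl-3-(3-oxopropyl)oxiran-2-yl]but-1-en-1-yl]-3-methylideneoxolan-2-one
Conditions: Dess–Martin periodinane, NaHCO3, CH2Cl2, 0 °C
Reagents that add atoms: none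
Why: Buffered Dess–Martin oxidation gives the γ,δ-epoxy aldehyde, which is used at once in the macrocyclisation.

Step 15
Reactants: 20 iodo aldehyde from step 14
Product: 21 (1S,2S,3E,7S,8S,11RS,12Z)-7,8-epoxy-11-hydroxycembra-3,12,15(17)-trien-16,2-olide (both C11 epimers)
Conditions: CrCl2 (8 equiv), NiCl2 (1 mol %), DMSO–THF, rt, 2 mM (syringe-pump addition)
Reagents that add atoms: none
Why: Nozaki–Hiyama–Kishi macrocyclisation (Ni-catalysed oxidative addition to the vinyl iodide, transmetalation to Cr(III), chemoselective addition to the aldehyde) keeps the Z-geometry and tolerates lactone and epoxide; the new C11 carbinol forms as both epimers, which is accepted because C11 is re-set in step 20.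

Step 16
Reactants: 21 macrocyclic epoxy alcohol from step 15
Product: 22 (1S,2S,3E,7S,8S,11RS,12Z)-11-{[tert-butyl(dimethyl)silyl]oxy}-7,8-epoxycembra-3,12,15(17)-trien-16,2-olide
Conditions: TBSCl, imidazole, DMAP (cat.), DMF, rt
Reagents that add atoms: tert-butyldimethylsilyl chloride, CC(C)(C)[Si](C)(C)Cl
Why: Silylation under non-acidic conditions removes the free C11 hydroxyl, which would otherwise open the 7,8-epoxide in a 5-exo mode (tetrahydrofuran) in the acid-catalysed step that follows.

Step 17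
Reactants: 22 silyl-protected macrocyclic epoxide from step 16
Product: 23 (1S,2S,3E,7S,8R,11RS,12Z)-11-{[tert-butyl(dimethyl)silyl]oxy}-8-hydroperoxy-7-hydroxycembra-3,12,15(17)-trien-16,2-olide
Conditions: H2O2 (anhydrous ethereal solution, 15 equiv), phosphomolybdic acid (3 mol %), Et2O, 0 °C → rt
Reagents that add atoms: hydrogen peroxide, OO
Why: Phosphomolybdic-acid-catalysed perhydrolysis of a trisubstituted epoxide: H2O2 attacks the tertiary C8 with inversion (borderline SN2), giving the anti C7-OH/C8-OOH pair (7S,8R), the large excess of H2O2 being meant to outrun transannular alkene participation.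

Step 18
Reactants: 23 hydroxy hydroperoxide from step 17
Product: 25 (1S,2S,3E,7S,8R,11RS,12Z)-7-acetoxy-11-{[tert-butyl(dimethyl)silyl]oxy}-8-[(triethylsilyl)peroxy]cembra-3,12,15(17)-trien-16,2-olide, via silyl peroxide alcohol 24 (not isolated)
Conditions: TESCl (1.05 equiv), imidazole, CH2Cl2, −40 °C; then Ac2O, pyridine, DMAP, 0 °C → rt
Reagents that add atoms: chlorotriethylsilane, CC[Si](Cl)(CC)CC; acetic anhydride, CC(=O)OC(C)=O
Why: Chemoselective O-silylation then acetylation: the hydroperoxide (pKa about 12.5, unhindered terminal oxygen) should take the silyl chloride before the hindered secondary C7 alcohol, which is then the only acylable site.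

Step 19
Reactants: 25 silylperoxy acetate from step 18
Product: 26 (1S,2S,3E,7S,8R,11RS,12Z)-7-acetoxy-8-hydroperoxy-11-hydroxycembra-3,12,15(17)-trien-16,2-olide
Conditions: HF·pyridine, pyridine, THF, 0 °C → rt
Reagents that add atoms: none
Why: Fluoride-mediated desilylation buffered with pyridine cleaves both the peroxy-silyl group and the allylic silyl ether while acetate, lactone and the O–O bond should stay intact.

Step 20
Reactants: 26 hydroperoxy allylic alcohol (both C11 epimers)
Product: 27 denticulatolide, (1S,2S,3E,7S,8R,11S,12Z)-7-acetoxy-8,11-epidioxycembra-3,12,15(17)-trien-16,2-olide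
Conditions: Re2O7 (5 mol %), CH2Cl2 (5 mM), −30 → 0 °C
Reagents that add atoms: none
Why: Proposed new method: Re2O7 should convert the free C11 allylic alcohol of either epimer into its perrhenate ester, which ionises to the C11–C12–C13 allyl cation (or a tight ion pair), and the pendant C8 hydroperoxide then attacks C11 with loss of water; the closest known reaction types are the Re2O7-catalysed, stereoconvergent dehydrative cyclisation of allylic alcohols bearing a pendant hydroxyl to 2,6-cis-tetrahydropyrans and the Re(VII)- or acid-catalysed alkylation of hydroperoxides (peroxyacetalisation, tertiary and allylic peroxide formation). The 1,2-dioxane closes in a 6-exo-trig mode (attack on the sp2 terminus C11 with C12=C13 exocyclic), attack at C13 being excluded because it would give an eight-membered peroxide. The new stereocentre C11 is set by the ring system and not by the precursor: with C8 fixed as R, only closure that places the C8–C7 and C11–C12 bonds cis on the dioxane (11S) lets the ten-atom C12-to-C7 chain span the ring, the 11R isomer needing a trans-bridged bicyclo[10.2.2] frame, so both epimers of 26 should funnel into one product. The step needs chemoselective ionisation (Re2O7 activates only the free hydroxyl, not the allylic lactone C2–O or the acetate), a single internal nucleophile (C7–O is acetylated, so no tetrahydropyran can form) and retention of the 12Z geometry, which rests on the high rotation barrier of a 1,3-dialkylallyl cation and on capture outrunning 1,3-transposition at low temperature.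

## Compound list

1 | (2E,6E)-farnesol | OC/C=C(\C)CC/C=C(\C)CCC=C(C)C | starting material
2 | (2E,6E)-10-bromo-3,7,11-trimethyldodeca-2,6-diene-1,11-diol (racemic) | OC/C=C(\C)CC/C=C(\C)CCC(Br)C(C)(C)O | intermediate
3 | (2E,6E)-9-(3,3-dimethyloxiran-2-yl)-3,7-dimethylnona-2,6-dien-1-ol (10,11-epoxyfarnesol, racemic) | OC/C=C(\C)CC/C=C(\C)CCC1OC1(C)C | intermediate
4 | (4E,8E)-10-hydroxy-4,8-dimethyldeca-4,8-dienal | OC/C=C(\C)CC/C=C(\C)CCC=O | intermediate
5 | (2E,6E)-3,7-dimethyldeca-2,6-diene-1,10-diol | OC/C=C(\C)CC/C=C(\C)CCCO | intermediate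
6 | (2E,6E)-10-hydroxy-3,7-dimethyldeca-2,6-dienal | O=C/C=C(\C)CC/C=C(\C)CCCO | intermediate
7 | (2E,6E)-10-{[tert-butyl(dimethyl)silyl]oxy}-3,7-dimethyldeca-2,6-dienal | O=C/C=C(\C)CC/C=C(\C)CCCO[Si](C)(C)C(C)(C)C | intermediate
8 | 3-[(4-methoxybenzyl)oxy]propanal | O=CCCOCc1ccc(OC)cc1 | starting material
9 | methyl acrylate | C=CC(=O)OC | starting material
10 | methyl 3-hydroxy-5-[(4-methoxybenzyl)oxy]-2-methylidenepentanoate (racemic) | C=C(C(=O)OC)C(O)CCOCc1ccc(OC)cc1 | intermediate
11 | methyl 3-acetoxy-5-[(4-methoxybenzyl)oxy]-2-methylidenepentanoate (racemic) | C=C(C(=O)OC)C(OC(C)=O)CCOCc1ccc(OC)cc1 | intermediate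
12 | methyl (2E)-5-[(4-methoxybenzyl)oxy]-2-[(4,4,5,5-tetramethyl-1,3,2-dioxaborolan-2-yl)methyl]pent-2-enoate | COC(=O)/C(CB1OC(C)(C)C(C)(C)O1)=C/CCOCc1ccc(OC)cc1 | intermediate
13 | methyl (3S,4S,5E,9E)-13-{[tert-butyl(dimethyl)silyl]oxy}-3-{2-[(4-methoxybenzyl)oxy]ethyl}-6,10-dimethyl-2-methylidene-4-[(4,4,5,5-tetramethyl-1,3,2-dioxaborolan-2-yl)oxy]trideca-5,9-dienoate | C=C(C(=O)OC)[C@H](CCOCc1ccc(OC)cc1)[C@@H](OB1OC(C)(C)C(C)(C)O1)/C=C(\C)CC/C=C(\C)CCCO[Si](C)(C)C(C)(C)C | intermediate
14 | (4S,5S)-5-[(1E,5E)-9-{[tert-butyl(dimethyl)silyl]oxy}-2,6-dimethylnona-1,5-dien-1-yl]-4-{2-[(4-methoxybenzyl)oxy]ethyl}-3-methylideneoxolan-2-one | C=C1C(=O)O[C@@H](/C=C(\C)CC/C=C(\C)CCCO[Si](C)(C)C(C)(C)C)[C@H]1CCOCc1ccc(OC)cc1 | intermediate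
15 | (4S,5S)-5-[(1E)-4-[(2S,3S)-3-(3-{[tert-butyl(dimethyl)silyl]oxy}propyl)-3-methyloxiran-2-yl]-2-methylbut-1-en-1-yl]-4-{2-[(4-methoxybenzyl)oxy]ethyl}-3-methylideneoxolan-2-one | C=C1C(=O)O[C@@H](/C=C(\C)CC[C@@H]2O[C@@]2(C)CCCO[Si](C)(C)C(C)(C)C)[C@H]1CCOCc1ccc(OC)cc1 | intermediate
16 | (4S,5S)-5-[(1E)-4-[(2S,3S)-3-(3-{[tert-butyl(dimethyl)silyl]oxy}propyl)-3-methyloxiran-2-yl]-2-methylbut-1-en-1-yl]-4-(2-hydroxyethyl)-3-methylideneoxolan-2-one | C=C1C(=O)O[C@@H](/C=C(\C)CC[C@@H]2O[C@@]2(C)CCCO[Si](C)(C)C(C)(C)C)[C@H]1CCO | intermediate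
17 | (4S,5S)-5-[(1E)-4-[(2S,3S)-3-(3-{[tert-butyl(dimethyl)silyl]oxy}propyl)-3-methyloxiran-2-yl]-2-methylbut-1-en-1-yl]-3-methylidene-4-(2-oxoethyl)oxolan-2-one | C=C1C(=O)O[C@@H](/C=C(\C)CC[C@@H]2O[C@@]2(C)CCCO[Si](C)(C)C(C)(C)C)[C@H]1CC=O | intermediate
18 | (4S,5S)-5-[(1E)-4-[(2S,3S)-3-(3-{[tert-butyl(dimethyl)silyl]oxy}propyl)-3-methyloxiran-2-yl]-2-methylbut-1-en-1-yl]-4-[(2Z)-3-iodobut-2-en-1-yl]-3-methylideneoxolan-2-one | C=C1C(=O)O[C@@H](/C=C(\C)CC[C@@H]2O[C@@]2(C)CCCO[Si](C)(C)C(C)(C)C)[C@H]1C/C=C(/C)I | intermediate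
19 | (4S,5S)-5-[(1E)-4-[(2S,3S)-3-(3-hydroxypropyl)-3-methyloxiran-2-yl]-2-methylbut-1-en-1-yl]-4-[(2Z)-3-iodobut-2-en-1-yl]-3-methylideneoxolan-2-one | C=C1C(=O)O[C@@H](/C=C(\C)CC[C@@H]2O[C@@]2(C)CCCO)[C@H]1C/C=C(/C)I | intermediate
20 | (4S,5S)-4-[(2Z)-3-iodobut-2-en-1-yl]-5-[(1E)-2-methyl-4-[(2S,3S)-3-methyl-3-(3-oxopropyl)oxiran-2-yl]but-1-en-1-yl]-3-methylideneoxolan-2-one | C=C1C(=O)O[C@@H](/C=C(\C)CC[C@@H]2O[C@@]2(C)CCC=O)[C@H]1C/C=C(/C)I | intermediate
21 | (1S,2S,3E,7S,8S,11RS,12Z)-7,8-epoxy-11-hydroxycembra-3,12,15(17)-trien-16,2-olide | C=C1C(=O)O[C@H]2/C=C(\C)CC[C@@H]3O[C@@]3(C)CCC(O)/C(C)=C\C[C@@H]12 | intermediate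
22 | (1S,2S,3E,7S,8S,11RS,12Z)-11-{[tert-butyl(dimethyl)silyl]oxy}-7,8-epoxycembra-3,12,15(17)-trien-16,2-olide | C=C1C(=O)O[C@H]2/C=C(\C)CC[C@@H]3O[C@@]3(C)CCC(O[Si](C)(C)C(C)(C)C)/C(C)=C\C[C@@H]12 | intermediate
23 | (1S,2S,3E,7S,8R,11RS,12Z)-11-{[tert-butyl(dimethyl)silyl]oxy}-8-hydroperoxy-7-hydroxycembra-3,12,15(17)-trien-16,2-olide | C=C1C(=O)O[C@H]2/C=C(\C)CC[C@H](O)[C@@](OO)(C)CCC(O[Si](C)(C)C(C)(C)C)/C(C)=C\C[C@@H]12 | intermediate
24 | (1S,2S,3E,7S,8R,11RS,12Z)-11-{[tert-butyl(dimethyl)silyl]oxy}-7-hydroxy-8-[(triethylsilyl)peroxy]cembra-3,12,15(17)-trien-16,2-olide | C=C1C(=O)O[C@H]2/C=C(\C)CC[C@H](O)[C@@](OO[Si](CC)(CC)CC)(C)CCC(O[Si](C)(C)C(C)(C)C)/C(C)=C\C[C@@H]12 | intermediate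
25 | (1S,2S,3E,7S,8R,11RS,12Z)-7-acetoxy-11-{[tert-butyl(dimethyl)silyl]oxy}-8-[(triethylsilyl)peroxy]cembra-3,12,15(17)-trien-16,2-olide | C=C1C(=O)O[C@H]2/C=C(\C)CC[C@H](OC(C)=O)[C@@](OO[Si](CC)(CC)CC)(C)CCC(O[Si](C)(C)C(C)(C)C)/C(C)=C\C[C@@H]12 | intermediate
26 | (1S,2S,3E,7S,8R,11RS,12Z)-7-acetoxy-8-hydroperoxy-11-hydroxycembra-3,12,15(17)-trien-16,2-olide | C=C1C(=O)O[C@H]2/C=C(\C)CC[C@H](OC(C)=O)[C@@](OO)(C)CCC(O)/C(C)=C\C[C@@H]12 | intermediate
27 | denticulatolide, (1S,2S,3E,7S,8R,11S,12Z)-7-acetoxy-8,11-epidioxycembra-3,12,15(17)-trien-16,2-olide | C=C1C(=O)O[C@H]2/C=C(\C)CC[C@H](OC(C)=O)[C@@]3(C)CC[C@H](OO3)/C(C)=C\C[C@@H]12 | target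

## Step count and risks

Total step count: 20. Longest linear sequence: 17 steps (steps 1–4 and 8–20, from farnesol).

Steps most likely to fail:

Step 20 (Proposed new method). What may go wrong is ionisation without ring closure: elimination to a diene, 1,3-transposition through the perrhenate with erosion of the 12Z geometry, or acid-induced Hock-type cleavage of the tertiary hydroperoxide. The fallback uses known reaction types and moves C11 to the ketone level. It sets out from 21: Dess–Martin oxidation should give the Z-epoxy enone F1. Phosphomolybdic-acid-catalysed perhydrolysis of its epoxide at C8 then places a hydroperoxide 1,4 to the ketone, and this adds to the carbonyl to give the cyclic peroxyhemiketal (1,2-dioxan-3-ol) F2. Ac2O/pyridine should acetylate only the secondary C7 hydroxyl to give the C7 acetate F3. Et3SiH/TMSOTf in CH2Cl2 at −78 °C then reduces the peroxyhemiketal through its peroxycarbenium ion, hydride arriving on the face away from the macrocyclic bridge, and the route is rejoined at 27.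

Step 8. What may go wrong is slow allyl transfer from the ester-deactivated boronate under the chiral acid, with insufficient facial selectivity, or loss of the syn relationship if the acid promotes ionisation of the adduct. The fallback replaces catalyst control by a chiral ligand on boron and needs no acid. It sets out from acetate 11 (with enal 7): palladium-catalysed borylation with tetrahydroxydiboron should give the allylboronic acid F4, and esterification with D-(−)-diisopropyl tartrate (MgSO4) the (S,S)-tartrate allylboronate F5. This electron-poor boronate should add to 7 without catalyst at −78 °C in toluene (Roush-type reagent control, same chair and syn outcome) to give the borate adduct F6, which lactonises on mildly acidic work-up, so the route is rejoined at 14.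

Step 18. What may go wrong is poor discrimination between the two hydroxylic sites: silylation of the C7 alcohol as well as the hydroperoxide, or acylation at the peroxide oxygen after silyl loss. The fallback differentiates the two oxygens by leaving-group ability instead of kinetics. It sets out from 23: trimethyl orthoacetate with catalytic PPTS should tie C7–O and C8–OO into the cyclic peroxy-orthoester (a 3-methoxy-3-methyl-1,2,4-trioxane) F7. Mild aqueous acetic acid then opens it, the tetrahedral intermediate expelling the better leaving group (the peroxide oxygen), to give the C7 acetate with free C8 hydroperoxide F8. HF·pyridine removes the C11 silyl ether and the route is rejoined at 26.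

Further compounds
F1 | step 20 | (1S,2S,3E,7S,8S,12Z)-7,8-epoxy-11-oxocembra-3,12,15(17)-trien-16,2-olide | C=C1C(=O)O[C@H]2/C=C(\C)CC[C@@H]3O[C@@]3(C)CCC(=O)/C(C)=C\C[C@@H]12
F2 | step 20 | (1S,2S,3E,7S,8R,12Z)-8,11-epidioxy-7,11-dihydroxycembra-3,12,15(17)-trien-16,2-olide (hemiketal epimers at C11) | C=C1C(=O)O[C@H]2/C=C(\C)CC[C@H](O)[C@@]3(C)CCC(O)(OO3)/C(C)=C\C[C@@H]12
F3 | step 20 | (1S,2S,3E,7S,8R,12Z)-7-acetoxy-8,11-epidioxy-11-hydroxycembra-3,12,15(17)-trien-16,2-olide (hemiketal epimers at C11) | C=C1C(=O)O[C@H]2/C=C(\C)CC[C@H](OC(C)=O)[C@@]3(C)CCC(O)(OO3)/C(C)=C\C[C@@H]12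
F4 | step 8 | {(2E)-2-(methoxycarbonyl)-5-[(4-methoxybenzyl)oxy]pent-2-en-1-yl}boronic acid | COC(=O)/C(CB(O)O)=C/CCOCc1ccc(OC)cc1
F5 | step 8 | diisopropyl (4S,5S)-2-{(2E)-2-(methoxycarbonyl)-5-[(4-methoxybenzyl)oxy]pent-2-en-1-yl}-1,3,2-dioxaborolane-4,5-dicarboxylate | COC(=O)/C(CB1O[C@H](C(=O)OC(C)C)[C@@H](C(=O)OC(C)C)O1)=C/CCOCc1ccc(OC)cc1
F6 | step 8 | diisopropyl (4S,5S)-2-{[(3S,4S,5E,9E)-13-{[tert-butyl(dimethyl)silyl]oxy}-1-methoxy-3-{2-[(4-methoxybenzyl)oxy]ethyl}-6,10-dimethyl-2-methylidene-1-oxotrideca-5,9-dien-4-yl]oxy}-1,3,2-dioxaborolane-4,5-dicarboxylate | C=C(C(=O)OC)[C@H](CCOCc1ccc(OC)cc1)[C@@H](OB1O[C@H](C(=O)OC(C)C)[C@@H](C(=O)OC(C)C)O1)/C=C(\C)CC/C=C(\C)CCCO[Si](C)(C)C(C)(C)C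
F7 | step 18 | (1S,2S,3E,7S,8R,11RS,12Z)-11-{[tert-butyl(dimethyl)silyl]oxy}-7-O,8-OO-(1-methoxyethylidene) derivative of 8-hydroperoxy-7-hydroxycembra-3,12,15(17)-trien-16,2-olide (3-methoxy-3-methyl-1,2,4-trioxane, epimers at the orthoester carbon) | C=C1C(=O)O[C@H]2/C=C(\C)CC[C@@H]3OC(C)(OC)OO[C@]3(C)CCC(O[Si](C)(C)C(C)(C)C)/C(C)=C\C[C@@H]12
F8 | step 18 | (1S,2S,3E,7S,8R,11RS,12Z)-7-acetoxy-11-{[tert-butyl(dimethyl)silyl]oxy}-8-hydroperoxycembra-3,12,15(17)-trien-16,2-olide | C=C1C(=O)O[C@H]2/C=C(\C)CC[C@H](OC(C)=O)[C@@](OO)(C)CCC(O[Si](C)(C)C(C)(C)C)/C(C)=C\C[C@@H]12
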